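90.0% is the target that flask ash can reach if one partner serves one substrate, since [partner]/[substrate] as charged is that ratio; partner is then the limiting reagent.

the same everywhere: substrate 0.20 M

| flask | partner | second reagent | temperature | remark | time |
|---|---|---|---|---|---|
| ash | 0.18 M | 0.50 M | 90 °C | the very flask that is asked about, followed so far |  |
| larch | 0.18 M | 0.50 M | 85 °C | run made earlier |  |
| flask | 0.180 M | 0.500 M | 90 °C |  | 3.0 h |

| run | time / min | target / % |
|---|---|---|
| ash | 15.0 | 43.8 |
| ash | 30.0 | 65.0 |
| ash | 80.0 | 80.0 |
| ash | 180 | 79.1 |
| larch | 15.0 | 34.7 |
| larch | 30.0 | 55.5 |
| larch | 80.0 | 78.5 |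
| larch | 180 | 80.1 |

(readings scatter by 1 percentage point)

- what is added takes up no volume worth counting
- a reading or a percentage of target counts all its forms, free or not

- midnight: at 3.0 h add substrate, 50.0% of the amount charged, then wait 6.0 h
- spring: change nothing and wait 6.0 h more
- summer: at 3.0 h add partner, 50.0% of the amount charged, then wait 6.0 h
- winter: at 3.0 h raise the temperature by 10 K, then wait 6.0 h

1. target, in percent of the substrate first charged, at 3.0 h
2. which option adds most target ("none" when 2 percentage points or less is all one gets) (midnight / spring / summer / winter / none)
3. target present, in percent of the substrate first charged, after spring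
4. target present, in percent of the substrate first charged, after summer

Two numbers seem not to go together. Ash runs ahead of the cooler larch, by a factor of 1.26 at 15.0 min, yet the plateaus are 79.5% in ash and 79.3% in larch, both lower than the ceiling. Ash moves by 0.9 percentage points between its last two readings, less than the scatter, so the gap is not a matter of waiting.

We therefore read the plateau as a fixed return on partner. The partner yield, the part of the consumed partner that stands as target, is

share = plateau / ceiling = 88.4%

We expect 79.5% now and after spring, and nothing from midnight or winter. For summer we go round twice:

first round: gain = share × added partner = 40 points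

But substrate beyond the partner charge is 10 points, less than that gain, so the second round uses substrate:

second round: gain = share × 10 points = 8.8 points, giving 88.4%

The forecast gives 79.6%, 79.5% after spring and 93% after summer, picks summer, and calls the plateau a “nearly thermoneutral equilibrium”; our summer figure is lower.

The flask gives 77.6% now, 76.2% after spring and 86.2% after summer; summer adds 8.6 points.

    second reagent + intermediate → target (k = 0.00240 /M/s, Ea = 70.0 kJ/mol)
    crystals ⇌ target, rate k2*(cs2 - [target]) while solid is left; crystals form when [target] > cs2 (solubility = 0.0790 M, k = 0.00910 /s)
    target ⇌ isomer of the product (K = 0.350, k = 7.50 × 10⁻⁵ /s, Ea = 129 kJ/mol, ΔH = 41.0 kJ/mol)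
    substrate + partner → intermediate (k = 0.0500 /M/s, Ea = 53.0 kJ/mol)
    (constants at 90 °C)

Summer's 8.6 points stands beside our 8.8 points. At 180 min the flask holds 12.4% of isomer of the product, which with target makes 90.0%. In a neighbour flask with 0.11 M of partner, the ceiling is 55.0% and the same share gives 48.6%. That neighbour flask stands at 42.7%, with 12.3% of isomer of the product and 3.28% of crystals, against 38.1% of crystals in the flask.

The earlier runs and the new flask were generated by integration with made-up constants, and the scatter is random.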